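Per hour is the unit I would reckon in, and you asked for a quick number, so here is one with its working.

in all of them: J 28 mM; D 2 mol% (in portions, 4)

| run | E | L | temperature | remark | time |
|---|---|---|---|---|---|
| north-west | 3 mM (held) | 3.4 mol% | −20 °C | run made earlier; portions every 2.0 h |  |
| Thursday's | 3.0 mM (held) | 1.7 mol% |  | at −20 °C until 30 h, from then on at 5 °C; the portions of D follow each other after 2.0 h, the first at the start | 2.5 d |
| Sunday's | 3.0 mM (held) | 1.7 mol% |  | at −20 °C throughout; the portions of D follow each other after 2.0 h, the first at the start | 2.5 d |

north-west run (percent of the J charged)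

| time / h | X / % | J / % |
|---|---|---|
| 1.50 | 0 | 72.9 |
| 4.00 | 3.3 | 42.3 |
| 8.00 | 12.3 | 17.5 |
| 12.0 | 25.2 | 7.6 |

(standard deviation of a reading: 0.5 percentage points)

- at the start none of G is dissolved
- what was read earlier has a scatter of 0.5 percentage points, one standard deviation
- steps thought possible: J + L -> L + Z; G + D + Z -> D + X; G <-> Q; E <-> G
- the earlier runs do not show what temperature does; that part of a forecast is a guess
- no earlier run changes the charge of L; that part of a forecast is a guess

- which of the two ends with the higher amount of X, in percent of the J charged ("neither" if they lie within 2 percentage points) (Thursday's / Sunday's / neither)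
- X at the end, in percent of the J charged, Thursday's
- X at the end, in percent of the J charged, Sunday's

1. In the north-west run, J decays as a first-order curve, with a constant of 0.215 h⁻¹ from the first reading to the last. No earlier run changes L, so scaling with L is a guess: half of that gives 0.108 h⁻¹ for Thursday's and Sunday's.

2. Z is whatever is neither J nor X. In the north-west run, between 8.00 h and 12.0 h, X rose by 13 percentage points while Z averaged 68.7%. Dividing gives the clearing constant, the share of the Z present that becomes X each hour: 0.0469 h⁻¹. With G and D taken as steady it is a pseudo-first-order constant, and as a reading it carries the scatter of the readings.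

3. For Sunday's, my first pass lets J become Z at the start, which leaves 5.98% of Z at the end. Now put that back in and go round again. Z arrives late, on average by the mean life of J, 9.29 h, so its clock starts then. That leaves Sunday's with 9.25% of Z at the end, and its X comes to 90.8%.

4. Thursday's follows Sunday's until 30 h, when the same reckoning leaves 37.8% of Z. What warming does is unread. If it gave 2 times the clearing constant, which is my assumption, Z in Thursday's would end at 2.26%.

Your forecast puts Thursday's ahead, with Thursday's at 97% (88% to 100%) and Sunday's at 87% (74% to 95%), and it says of the warming: “though less gas may dissolve and the temperature effect is a guess”. We pick the same flask, and my Sunday's figure is higher than yours but inside your range.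

Thursday's ended at >99.9% and Sunday's at 91.3%.

J + L → L + Z (k = 232 M⁻¹ h⁻¹, Ea = 39.0 kJ mol⁻¹); G + D + Z → D + X (k = 49000 M⁻² h⁻¹, Ea = 39.0 kJ mol⁻¹); G ⇌ Q (K = 28.6, k = 0.247 h⁻¹, Ea = 75.0 kJ mol⁻¹, ΔH = −19.0 kJ mol⁻¹); E ⇌ G, rate k4*(csat - [G]) (kL = 0.688 h⁻¹); (constants at −20 °C) Going from Thursday's temperature programme to Sunday's moved X by −8.7 points. On Sunday's, Z fell from 38.8% at 1.25 d to 8.57% at 2.50 d, an apparent constant of 0.0503 h⁻¹ beside the clearing constant of 0.0469 h⁻¹. The neighbouring flask, Thursday's stopped at 40 h, had Z down from 38.8% to 9.26% in 10.0 h after warming, an apparent constant of 0.143 h⁻¹, faster than the clearing constant by a factor of 3.05.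

All runs are calculated from invented constants.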